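**Plan**
- Retrosynthesis: the C1–C2 and C3–C4 bonds of the saturated ring B are cut together. C1 (carbinol) and C4 (naphthyl-bearing methine) are benzylic carbons on the adjacent ring-A carbons C8a and C4a, so they are the two ends of a hydroxy-o-quinodimethane, and C2–C3 is an ethylene unit.
- The quinodimethane is the photoenol of a 2-(naphthylmethyl)-3-methoxybenzaldehyde. Ethylene is delivered as phenyl vinyl sulfone; the sulfonyl group activates, binds the chiral titanium template and is removed at the end.
- The aldehyde is cut at the CH2–naphthyl bond into a benzylic zinc reagent (from methyl 3-methoxy-2-methylbenzoate) and a 4-bromonaphthyl tosylate (from 8-methoxynaphthalen-1-ol).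
- Forward: two short arene sequences, Negishi union, ester-to-aldehyde adjustment, photoenolization/Diels–Alder closure of ring B, then one electron-transfer step that removes the sulfonyl and tosyl groups.
- Stereochemistry: C1/C4 cis from the outward,outward dienol and suprafacial addition; absolute configuration from the TADDOLate on titanium; C2 is a temporary centre.

Key step: step 7

Assumption: the diene face left open by one of the two TADDOLate antipodes is taken to be the one that leads to the (1S,4S) series; that antipode is identified by a test reaction.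

Step 1
Reactants: 1 methyl 3-methoxy-2-methylbenzoate
Product: 2 methyl 2-(bromomethyl)-3-methoxybenzoate
Conditions: NBS (1.05 equiv), AIBN (cat.), PhCF3, 85 °C
Reagents that add atoms: N-bromosuccinimide, O=C1CCC(=O)N1Br
Why: Wohl–Ziegler radical bromination at the only benzylic C–H position; the ester deactivates the ring toward electrophilic bromination.

Step 2
Reactants: 3 8-methoxynaphthalen-1-ol
Product: 4 4-bromo-8-methoxynaphthalen-1-ol
Conditions: NBS (1.0 equiv), MeCN, −20 to 0 °C, dark
Reagents that add atoms: N-bromosuccinimide, O=C1CCC(=O)N1Br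
Why: Electrophilic aromatic bromination; the free hydroxyl is the strongest donor and, being hydrogen-bonded to the peri-methoxy oxygen, should direct the reagent to its para position C4 rather than to C2 or to the methoxy-bearing ring.

Step 3
Reactants: 4 4-bromo-8-methoxynaphthalen-1-ol
Product: 5 4-bromo-8-methoxynaphthalen-1-yl 4-methylbenzenesulfonate
Conditions: TsCl (1.2 equiv), Et3N, DMAP (cat.), CH2Cl2, 0 °C to rt
Reagents that add atoms: p-toluenesulfonyl chloride, Cc1ccc(cc1)S(=O)(=O)Cl
Why: DMAP-catalysed sulfonylation of the naphthol; the tosylate is a non-acidic, electron-poor mask that tolerates organozinc, hydride, oxidant and light and is cleaved by the same electron-transfer conditions as the sulfone in step 8.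

Step 4
Reactants: 2 methyl 2-(bromomethyl)-3-methoxybenzoate; 5 4-bromo-8-methoxynaphthalen-1-yl 4-methylbenzenesulfonate
Product: 7 methyl 3-methoxy-2-{[5-methoxy-4-(tosyloxy)naphthalen-1-yl]methyl}benzoate, via benzylic zinc bromide 6 (not isolated)
Conditions: Zn dust (1.5 equiv), LiCl, THF, 0 °C; then 5, Pd(OAc)2 (2 mol%), SPhos (4 mol%), THF, 25 °C
Reagents that add atoms: none
Why: Ester-tolerant zinc insertion into the benzylic C–Br bond followed by Negishi coupling, in which zerovalent palladium should insert into the aryl C–Br bond far faster than into the aryl sulfonate C–O bond.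

Step 5
Reactants: 7 methyl 3-methoxy-2-{[5-methoxy-4-(tosyloxy)naphthalen-1-yl]methyl}benzoate
Product: 8 4-[2-(hydroxymethyl)-6-methoxybenzyl]-8-methoxynaphthalen-1-yl 4-methylbenzenesulfonate
Conditions: i-Bu2AlH (2.5 equiv), CH2Cl2, −78 to 0 °C; aq. potassium sodium tartrate
Reagents that add atoms: none
Why: Hydride reduction of the methyl ester to the primary alcohol at low temperature, where aryl sulfonates and aryl methyl ethers are untouched.

Step 6
Reactants: 8 4-[2-(hydroxymethyl)-6-methoxybenzyl]-8-methoxynaphthalen-1-yl 4-methylbenzenesulfonate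
Product: 9 4-(2-formyl-6-methoxybenzyl)-8-methoxynaphthalen-1-yl 4-methylbenzenesulfonate
Conditions: MnO2 (activated, 15 equiv), CH2Cl2, rt
Reagents that add atoms: none
Why: Selective heterogeneous oxidation of a benzylic alcohol to the aldehyde, with no over-oxidation and no attack on the diarylmethane CH2.

Step 7
Reactants: 9 4-(2-formyl-6-methoxybenzyl)-8-methoxynaphthalen-1-yl 4-methylbenzenesulfonate; 10 phenyl vinyl sulfone
Product: 12 (1R,2S,4S)-5-methoxy-4-[5-methoxy-4-(tosyloxy)naphthalen-1-yl]-2-(phenylsulfonyl)-1,2,3,4-tetrahydronaphthalen-1-ol (all-cis), via hydroxy-o-quinodimethane 11 (not isolated)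
Conditions: 10 (3 equiv), Ti(Oi-Pr)4 (1.5 equiv), TADDOL (1.6 equiv, antipode giving 12), toluene, argon, 365 nm LED, 20 °C; aq. NaHCO3
Reagents that add atoms: none
Why: Proposed new method: excitation of the aldehyde n,π* band of 9 triggers 1,5-hydrogen transfer from the doubly benzylic CH2 to the carbonyl oxygen, and the 1,4-biradical relaxes to the outward,outward hydroxy-o-quinodimethane 11 (the isomer with inward OH returns to 9 by a 1,5-hydrogen shift); 11 binds through its oxygen to Ti(TADDOLate)(Oi-Pr)2 in place of one isopropoxide while a sulfonyl oxygen of 10 binds the same metal, and a templated suprafacial [4+2] addition follows in which ring A regains its aromaticity. The closest known reaction types are the Ti(Oi-Pr)4/TADDOL-mediated enantioselective photoenolization/Diels–Alder reaction of 2-alkylbenzaldehydes with enones and enoates, the photoenol Diels–Alder reaction of 2-benzylbenzaldehydes, and additions of o-quinodimethanes to vinyl sulfones; what is new is a sulfonyl instead of a carbonyl oxygen as the titanium-binding site, argued from the similar donor strength of sulfones and esters and the same six-membered O–Ti···O=S array in the transition state. Ring B, the only ring closed, forms by an intermolecular concerted [4πs+2πs] cycloaddition across the two exocyclic carbons of the quinodimethane. C1 and C4 come out cis because OH and naphthyl both occupy outward positions of 11 and the dienophile adds to one face; C2 (sulfonyl cis to OH) follows from the endo, titanium-bridged approach and is erased in step 8; the absolute configuration comes from the TADDOLate aryl groups, which leave one diene face open. The step needs the outward naphthyl geometry (the inward position clashes with the C1–H across the diene, although the neighbouring methoxy group forces the naphthyl to twist), sulfonyl-next-to-carbinol regiochemistry (largest HOMO coefficient at the aryl-bearing terminus of the 1-oxy diene, reinforced by the template), and hydrogen transfer faster than energy transfer to the naphthalene (favoured by the weak doubly benzylic C–H bond).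

Step 8
Reactants: 12 (1R,2S,4S)-5-methoxy-4-[5-methoxy-4-(tosyloxy)naphthalen-1-yl]-2-(phenylsulfonyl)-1,2,3,4-tetrahydronaphthalen-1-ol
Product: 13 (1S,4S)-4-(4-hydroxy-5-methoxynaphthalen-1-yl)-5-methoxy-1,2,3,4-tetrahydronaphthalen-1-ol
Conditions: Mg turnings (20 equiv), MeOH–THF, 0 to 40 °C, ultrasound; aq. NH4Cl
Reagents that add atoms: none
Why: Electron-transfer (dissolving-metal) reduction should cleave the alkyl C–SO2Ph bond, with protonation at C2 by methanol, and the aryl O–SO2Ar bond in one operation, while C1 (held as an alkoxide, too poor a leaving group for Julia-type elimination) and C4 are not involved and keep their configuration.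

**Compound list**
1 | methyl 3-methoxy-2-methylbenzoate | COC(=O)c1cccc(OC)c1C | starting material
2 | methyl 2-(bromomethyl)-3-methoxybenzoate | COC(=O)c1cccc(OC)c1CBr | intermediate
3 | 8-methoxynaphthalen-1-ol | COc1cccc2cccc(O)c12 | starting material
4 | 4-bromo-8-methoxynaphthalen-1-ol | COc1cccc2c(Br)ccc(O)c12 | intermediate
5 | 4-bromo-8-methoxynaphthalen-1-yl 4-methylbenzenesulfonate | COc1cccc2c(Br)ccc(OS(=O)(=O)c3ccc(C)cc3)c12 | intermediate
6 | [2-methoxy-6-(methoxycarbonyl)benzyl]zinc bromide | COC(=O)c1cccc(OC)c1C[Zn]Br | intermediate (not isolated)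
7 | methyl 3-methoxy-2-{[5-methoxy-4-(tosyloxy)naphthalen-1-yl]methyl}benzoate | COC(=O)c1cccc(OC)c1Cc1ccc(OS(=O)(=O)c2ccc(C)cc2)c2c(OC)cccc12 | intermediate
8 | 4-[2-(hydroxymethyl)-6-methoxybenzyl]-8-methoxynaphthalen-1-yl 4-methylbenzenesulfonate | OCc1cccc(OC)c1Cc1ccc(OS(=O)(=O)c2ccc(C)cc2)c2c(OC)cccc12 | intermediate
9 | 4-(2-formyl-6-methoxybenzyl)-8-methoxynaphthalen-1-yl 4-methylbenzenesulfonate | O=Cc1cccc(OC)c1Cc1ccc(OS(=O)(=O)c2ccc(C)cc2)c2c(OC)cccc12 | intermediate
10 | phenyl vinyl sulfone | C=CS(=O)(=O)c1ccccc1 | starting material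
11 | outward,outward hydroxy-o-quinodimethane (photoenol of 9; OH and naphthyl both pointing away from the diene interior) | O/C=C1\C=CC=C(OC)/C1=C\c1ccc(OS(=O)(=O)c2ccc(C)cc2)c2c(OC)cccc12 | intermediate (not isolated)
12 | (1R,2S,4S)-5-methoxy-4-[5-methoxy-4-(tosyloxy)naphthalen-1-yl]-2-(phenylsulfonyl)-1,2,3,4-tetrahydronaphthalen-1-ol (OH, sulfonyl and naphthyl on one face) | COc1cccc2c1[C@H](c1ccc(OS(=O)(=O)c3ccc(C)cc3)c3c(OC)cccc13)C[C@H](S(=O)(=O)c1ccccc1)[C@@H]2O | intermediate
13 | (1S,4S)-4-(4-hydroxy-5-methoxynaphthalen-1-yl)-5-methoxy-1,2,3,4-tetrahydronaphthalen-1-ol (cis) | COc1cccc2c1[C@H](c1ccc(O)c3c(OC)cccc13)CC[C@@H]2O | target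

**Step count and risks**
Total step count: 8. Longest linear sequence: 7 steps (from 3 through steps 2, 3, 4, 5, 6, 7, 8).

Steps most likely to fail:

1. Step 7 (bears the label). The sulfonyl oxygen may bind the titanium template too weakly, so that the dienophile adds without face discrimination and the adduct forms with low enantiomeric purity. The fallback uses known chemistry, sets out from 9 and comes back at 13. Irradiation of 9 with 10 at 365 nm in degassed toluene without titanium (the plain photoenol Diels–Alder reaction) should give the racemic all-cis adduct F1. Treatment with Mg in MeOH as in step 8 should give the racemic cis alcohol F2. Lipase-catalysed acylation (Novozym 435, vinyl acetate, MTBE, 30 °C) should then convert the (1R)-enantiomer, as the empirical rule for aryl alkyl carbinols predicts, into the (1R,4R)-acetate F3 and leave 13, which is separated by chromatography.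

2. Step 8. The C2 radical or anion formed on C–S cleavage may expel the C1 oxygen (Julia-type olefination), or the unactivated secondary sulfone may be cleaved only slowly. The fallback sets out from 12 and comes back at 13. Dess–Martin oxidation of 12 should give the β-keto sulfone F4, whose sulfonyl group is now α to a ketone and should be removed cleanly by SmI2 (THF–MeOH, −78 °C) to give the (4S)-tetralone F5. Corey–Bakshi–Shibata reduction with the (R)-methyl oxazaborolidine and BH3·SMe2 should set C1 under catalyst control and give the (1S,4S)-alcohol tosylate F6. Mg in MeOH, now cleaving only the aryl sulfonate, should give 13.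

3. Step 4. Wurtz-type homocoupling during zinc insertion, or slow transmetalation at the doubly ortho-substituted benzylic centre, may erode the coupling. The fallback sets out from 5 and comes back at 7. Miyaura borylation of 5 (B2pin2, Pd(dppf)Cl2, KOAc, dioxane, 80 °C) should give the naphthylboronic ester F7. Suzuki–Miyaura coupling of F7 with the benzylic bromide 2 (Pd(PPh3)4, K2CO3, DME–H2O, 70 °C) should give 7, so the metal sits on the naphthalene instead of the benzylic carbon.

**Further compounds**
F1 | step 7 | racemic all-cis 5-methoxy-4-[5-methoxy-4-(tosyloxy)naphthalen-1-yl]-2-(phenylsulfonyl)-1,2,3,4-tetrahydronaphthalen-1-ol (both enantiomers) | COc1cccc2c1[C@H](c1ccc(OS(=O)(=O)c3ccc(C)cc3)c3c(OC)cccc13)C[C@H](S(=O)(=O)c1ccccc1)[C@@H]2O.COc1cccc2c1[C@@H](c1ccc(OS(=O)(=O)c3ccc(C)cc3)c3c(OC)cccc13)C[C@@H](S(=O)(=O)c1ccccc1)[C@H]2O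
F2 | step 7 | racemic cis-4-(4-hydroxy-5-methoxynaphthalen-1-yl)-5-methoxy-1,2,3,4-tetrahydronaphthalen-1-ol (both enantiomers) | COc1cccc2c1[C@H](c1ccc(O)c3c(OC)cccc13)CC[C@@H]2O.COc1cccc2c1[C@@H](c1ccc(O)c3c(OC)cccc13)CC[C@H]2O
F3 | step 7 | (1R,4R)-4-(4-hydroxy-5-methoxynaphthalen-1-yl)-5-methoxy-1,2,3,4-tetrahydronaphthalen-1-yl acetate | COc1cccc2c1[C@@H](c1ccc(O)c3c(OC)cccc13)CC[C@H]2OC(C)=O
F4 | step 8 | (4S)-5-methoxy-4-[5-methoxy-4-(tosyloxy)naphthalen-1-yl]-2-(phenylsulfonyl)-3,4-dihydronaphthalen-1(2H)-one (C2 epimerisable, drawn without configuration) | COc1cccc2c1[C@H](c1ccc(OS(=O)(=O)c3ccc(C)cc3)c3c(OC)cccc13)CC(S(=O)(=O)c1ccccc1)C2=O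
F5 | step 8 | (4S)-5-methoxy-4-[5-methoxy-4-(tosyloxy)naphthalen-1-yl]-3,4-dihydronaphthalen-1(2H)-one | COc1cccc2c1[C@H](c1ccc(OS(=O)(=O)c3ccc(C)cc3)c3c(OC)cccc13)CCC2=O
F6 | step 8 | (1S,4S)-5-methoxy-4-[5-methoxy-4-(tosyloxy)naphthalen-1-yl]-1,2,3,4-tetrahydronaphthalen-1-ol | COc1cccc2c1[C@H](c1ccc(OS(=O)(=O)c3ccc(C)cc3)c3c(OC)cccc13)CC[C@@H]2O
F7 | step 4 | 8-methoxy-4-(4,4,5,5-tetramethyl-1,3,2-dioxaborolan-2-yl)naphthalen-1-yl 4-methylbenzenesulfonate | COc1cccc2c(B3OC(C)(C)C(C)(C)O3)ccc(OS(=O)(=O)c3ccc(C)cc3)c12
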